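## Retrosynthetic overview

1. Feature used: ring B (C1' aryl ether oxygen, C2' OH, C4' OMe, C6' pentyl) is an olivetol nucleus with one extra oxygen on C1'. The malonate/non-3-en-2-one construction of the olivetol ring therefore applies if the malonate carbon (future C1') already bears O8 of ring A.
2. Disconnections: benzyl groups off O6 and O2'; pyranone ring at O2–C1 and C3–C4 (C4a methyl of an orsellinate plus a hexanoyl unit); aromatic ring B back to a 4-aryloxycyclohexane-1,3-dione; C1'–C6' and C2'–C3' (Michael–Dieckmann); O8–C1' (SN2 on bromomalonate).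
3. Adjustment: ring A carries C1 as a tert-butyl ester. A methyl ester ortho to the O-malonate would be open to five-membered Dieckmann attack by the malonate anion (benzofuran-3-one formation), to hydroxide in the decarboxylation, and later to the O2' phenoxide.
4. Ring order: ring A is bought (orsellinic acid). Ring B is closed saturated, then decarboxylated, enol-etherified at C4' and dehydrogenated. The pyranone ring is closed last.

Key step: step 4

Atom labels: in every intermediate, ring A and the pyranone ring carry the isocoumarin numbers of the target (C1 carboxyl carbon, C3, C4, C4a, C5 to C8, C8a). Ring B carries C1' to C6' as above.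

Remark on the chemistry: the 1,3-diones are written in the diketo form although they are largely enolised. All compounds with a saturated ring B are racemic. The relative configuration given is the expected one and has no consequence, because the target is achiral.

## Route

Step 1
Reactants: 1 orsellinic acid (2,4-dihydroxy-6-methylbenzoic acid); 2 tert-butyl 2,2,2-trichloroacetimidate
Product: 3 tert-butyl 2,4-dihydroxy-6-methylbenzoate
Conditions: 2 (2 equiv), THF, rt
Reagents that add atoms: tert-butyl 2,2,2-trichloroacetimidate, CC(C)(C)OC(=N)C(Cl)(Cl)Cl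
Why: Imidate esterification: only the carboxylic acid is acidic enough to protonate the trichloroacetimidate, the tert-butyl cation equivalent is taken up by the carboxylate at room temperature, and so the two phenols stay free and the decarboxylation-prone acid is never heated.

Step 2
Reactants: 3 tert-butyl 2,4-dihydroxy-6-methylbenzoate; 4 benzyl bromide
Product: 5 tert-butyl 4-(benzyloxy)-2-hydroxy-6-methylbenzoate
Conditions: BnBr (1.05 equiv), K2CO3 (1.1 equiv), acetone, reflux
Reagents that add atoms: benzyl bromide, BrCc1ccccc1
Why: Williamson ether synthesis made site-selective by the substrate, since the C8 hydroxyl is hydrogen-bonded to the ester carbonyl and shielded by the tert-butyl ester, so that one equivalent of benzyl bromide should take the free and more acidic C6 hydroxyl.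

Step 3
Reactants: 5 tert-butyl 4-(benzyloxy)-2-hydroxy-6-methylbenzoate; 6 dimethyl bromomalonate
Product: 7 dimethyl 2-[5-(benzyloxy)-2-(tert-butoxycarbonyl)-3-methylphenoxy]propanedioate
Conditions: 6 (1.2 equiv, slow addition), K2CO3 (1.5 equiv), DMF, 40 °C; dilute acid work-up
Reagents that add atoms: dimethyl bromomalonate, COC(=O)C(Br)C(=O)OC
Why: SN2 O-alkylation of a phenoxide by a halomalonate, the usual way to aryloxymalonates, which makes the crowded O8–C1' bond while C1' is still an activated sp3 carbon, so that no hindered diaryl ether coupling is ever needed.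

Step 4
Reactants: 7 dimethyl 2-[5-(benzyloxy)-2-(tert-butoxycarbonyl)-3-methylphenoxy]propanedioate; 8 (E)-non-3-en-2-one
Product: 10 methyl 1-[5-(benzyloxy)-2-(tert-butoxycarbonyl)-3-methylphenoxy]-2,4-dioxo-6-pentylcyclohexane-1-carboxylate (racemic; aryloxy trans to pentyl drawn), via Michael adduct 9 (not isolated)
Conditions: NaOMe (1.2 equiv), MeOH, 0 °C; 8 (1.3 equiv), rt then reflux; cold 1 M HCl to pH 3
Reagents that add atoms: (E)-non-3-en-2-one, CCCCC/C=C/C(C)=O
Why: Proposed new method: NaOMe deprotonates C1' of 7, the stabilised tertiary anion adds reversibly to the β-carbon of 8 (bond C1'–C6', giving 9), proton exchange delivers the methyl ketone enolate (C3'), and this attacks one malonate ester (bond C2'–C3') with loss of methoxide; deprotonation of the resulting 1,3-dione at C3' drains both equilibria. The closest known reaction type is the Michael–Dieckmann annulation of malonates and alkylmalonates with alk-3-en-2-ones to 5-alkylcyclohexane-1,3-diones, and conjugate additions of heteroatom-substituted malonates are also known; what has not been shown is an O-aryl malonate as donor in the annulation, where the addition creates a fully substituted C1' next to the branched C6'. Ring B closes in the 6-(enolexo)-exo-trig mode. C6' forms without facial bias (racemate), and C1' is fixed relative to it by which of the two diastereotopic esters is attacked in a chair-like transition state with the pentyl group equatorial; the isomer with the bulky aryloxy group trans to pentyl is expected, but no selectivity is required because C1' loses its ester in step 5 and both centres become sp2 in step 7. The selectivity that is required is between acyl acceptors: the malonate anion could close in the 5-(enolexo)-exo-trig mode on the ring A ester (benzofuran-3-one formation, made irreversible by loss of a carbomethoxy group), which the tert-butyl ester flanked by two ortho substituents is there to block, while the ketone enolate reaches a malonate ester through a six-membered and the ring A ester only through a nine-membered transition state. Should a carbomethoxy group migrate from C1' to C5' before closure (abnormal Michael pathway), the isomeric dione ester would still converge on the same decarboxylated dione in step 5.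

Step 5
Reactants: 10 methyl 1-[5-(benzyloxy)-2-(tert-butoxycarbonyl)-3-methylphenoxy]-2,4-dioxo-6-pentylcyclohexane-1-carboxylate
Product: 12 tert-butyl 4-(benzyloxy)-2-[(2,4-dioxo-6-pentylcyclohexyl)oxy]-6-methylbenzoate (racemic; trans), via β-keto acid 11 (not isolated)
Conditions: 2 M aq NaOH, MeOH/THF, 60 °C; then 1 M HCl to pH 2, 45 °C
Reagents that add atoms: none
Why: Saponification followed by β-keto acid decarboxylation: hydroxide can reach only the C1' methyl ester (activated by the α-aryloxy group), because the tert-butyl ester resists acyl attack and the dione is masked as its enolate, and on acidification the acid loses CO2 through the cyclic six-centre transition state, C1' being reprotonated next to the C2' ketone where it can epimerise to the trans diequatorial arrangement.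

Step 6
Reactants: 12 tert-butyl 4-(benzyloxy)-2-[(2,4-dioxo-6-pentylcyclohexyl)oxy]-6-methylbenzoate; 13 methanol
Product: 14 tert-butyl 4-(benzyloxy)-2-[(4-methoxy-2-oxo-6-pentylcyclohex-3-en-1-yl)oxy]-6-methylbenzoate (racemic; trans)
Conditions: MeOH, p-TsOH·H2O (5 mol %), 3 Å molecular sieves, rt to 40 °C
Reagents that add atoms: methanol, CO
Why: Acid-catalysed, reversible enol etherification of a 1,3-dione under thermodynamic control, in which the vinylogous ester that keeps its carbonyl at C2' (next to the bulky, electron-withdrawing aryloxy-bearing C1') and places methoxy on the unencumbered C4' should be favoured, as with 4-substituted cyclohexane-1,3-diones, while any minor isomer can be separated and re-equilibrated under the same conditions.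

Step 7
Reactants: 14 tert-butyl 4-(benzyloxy)-2-[(4-methoxy-2-oxo-6-pentylcyclohex-3-en-1-yl)oxy]-6-methylbenzoate
Product: 15 tert-butyl 4-(benzyloxy)-2-(2-hydroxy-4-methoxy-6-pentylphenoxy)-6-methylbenzoate
Conditions: DDQ (1.1 equiv), 1,4-dioxane, 90 °C
Reagents that add atoms: none
Why: DDQ dehydrogenation of a cyclohexenone to a phenol, in which hydride loss from C6' of the extended dienol gives a pentadienyl cation stabilised by O2' and O4', loss of the C1' proton aromatises ring B and erases both stereocentres, and the aryl benzyl ether and the tert-butyl ester are inert to one equivalent of the quinone.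

Step 8
Reactants: 15 tert-butyl 4-(benzyloxy)-2-(2-hydroxy-4-methoxy-6-pentylphenoxy)-6-methylbenzoate; 4 benzyl bromide
Product: 16 tert-butyl 4-(benzyloxy)-2-[2-(benzyloxy)-4-methoxy-6-pentylphenoxy]-6-methylbenzoate
Conditions: BnBr (1.2 equiv), K2CO3 (1.5 equiv), DMF, rt
Reagents that add atoms: benzyl bromide, BrCc1ccccc1
Why: Williamson benzylation of the only free hydroxyl, which removes the acidic proton before the lithiation; the tert-butyl ester resists seven-membered lactonisation by the neighbouring phenoxide and the electron-rich ring A does not support a Smiles migration.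

Step 9
Reactants: 17 hexanoyl chloride; 18 N,O-dimethylhydroxylamine hydrochloride
Product: 19 N-methoxy-N-methylhexanamide
Conditions: K2CO3 (2.2 equiv), CH2Cl2/H2O, 0 °C to rt
Reagents that add atoms: N,O-dimethylhydroxylamine hydrochloride, CNOC.Cl
Why: Schotten–Baumann acylation of the amine set free by carbonate, which turns the acid chloride into a Weinreb amide that can be added to a carbanion without over-addition.

Step 10
Reactants: 16 tert-butyl 4-(benzyloxy)-2-[2-(benzyloxy)-4-methoxy-6-pentylphenoxy]-6-methylbenzoate; 19 N-methoxy-N-methylhexanamide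
Product: 21 tert-butyl 4-(benzyloxy)-2-[2-(benzyloxy)-4-methoxy-6-pentylphenoxy]-6-(2-oxoheptyl)benzoate, via benzylic lithium species 20 (not isolated)
Conditions: LiN(iPr)2 (commercial solution, 1.5 equiv), THF, −78 °C; 19 (1.5 equiv), −78 to −40 °C; AcOH quench
Reagents that add atoms: N-methoxy-N-methylhexanamide, CCCCCC(=O)N(C)OC
Why: Lateral lithiation of an ortho-toluate followed by Weinreb ketone synthesis: the C4a methyl is the only C–H conjugated with the ester and gives the benzylic anion, the chelated tetrahedral adduct holds the ketone back until the quench, and the tert-butyl ester suppresses self-condensation of the anion.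

Step 11
Reactants: 21 tert-butyl 4-(benzyloxy)-2-[2-(benzyloxy)-4-methoxy-6-pentylphenoxy]-6-(2-oxoheptyl)benzoate
Product: 23 6-(benzyloxy)-8-[2-(benzyloxy)-4-methoxy-6-pentylphenoxy]-3-pentyl-1H-isochromen-1-one, via keto acid 22 (not isolated)
Conditions: p-TsOH·H2O (0.3 equiv), toluene, 90 °C
Reagents that add atoms: none
Why: Acid-catalysed E1 loss of isobutene from the tert-butyl ester and cyclodehydration of the 2-(2-oxoalkyl)benzoic acid through its lactol (6-exo-trig attack of the carboxyl oxygen on C3, then loss of water across C3–C4), the standard enol lactonisation to 3-alkylisocoumarins, which under acid avoids the base-induced Claisen closure to a naphthalene-1,3-diol.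

Step 12
Reactants: 23 6-(benzyloxy)-8-[2-(benzyloxy)-4-methoxy-6-pentylphenoxy]-3-pentyl-1H-isochromen-1-one
Product: 24 6-hydroxy-8-(2-hydroxy-4-methoxy-6-pentylphenoxy)-3-pentyl-1H-isochromen-1-one (NP-007099)
Conditions: H2 (1 atm), 10% Pd/C, EtOAc, rt, stopped after uptake of two equivalents
Reagents that add atoms: none
Why: Catalytic hydrogenolysis of the two aryl benzyl ethers, which at one atmosphere is much faster than saturation of the trisubstituted C3–C4 bond of the conjugated enol lactone, while the methyl ether, the diaryl ether and the lactone are inert.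

## Compound list

1 | orsellinic acid (2,4-dihydroxy-6-methylbenzoic acid) | Cc1cc(O)cc(O)c1C(=O)O | starting material
2 | tert-butyl 2,2,2-trichloroacetimidate | CC(C)(C)OC(=N)C(Cl)(Cl)Cl | starting material
3 | tert-butyl 2,4-dihydroxy-6-methylbenzoate | Cc1cc(O)cc(O)c1C(=O)OC(C)(C)C | intermediate
4 | benzyl bromide | BrCc1ccccc1 | starting material
5 | tert-butyl 4-(benzyloxy)-2-hydroxy-6-methylbenzoate | Cc1cc(OCc2ccccc2)cc(O)c1C(=O)OC(C)(C)C | intermediate
6 | dimethyl bromomalonate | COC(=O)C(Br)C(=O)OC | starting material
7 | dimethyl 2-[5-(benzyloxy)-2-(tert-butoxycarbonyl)-3-methylphenoxy]propanedioate | COC(=O)C(Oc1cc(OCc2ccccc2)cc(C)c1C(=O)OC(C)(C)C)C(=O)OC | intermediate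
8 | (E)-non-3-en-2-one | CCCCC/C=C/C(C)=O | starting material
9 | dimethyl 2-[5-(benzyloxy)-2-(tert-butoxycarbonyl)-3-methylphenoxy]-2-(2-oxononan-4-yl)propanedioate (racemic) | CCCCC[C@@H](CC(C)=O)C(Oc1cc(OCc2ccccc2)cc(C)c1C(=O)OC(C)(C)C)(C(=O)OC)C(=O)OC | intermediate
10 | methyl 1-[5-(benzyloxy)-2-(tert-butoxycarbonyl)-3-methylphenoxy]-2,4-dioxo-6-pentylcyclohexane-1-carboxylate (racemic; aryloxy trans to pentyl) | CCCCC[C@H]1CC(=O)CC(=O)[C@@]1(Oc1cc(OCc2ccccc2)cc(C)c1C(=O)OC(C)(C)C)C(=O)OC | intermediate
11 | 1-[5-(benzyloxy)-2-(tert-butoxycarbonyl)-3-methylphenoxy]-2,4-dioxo-6-pentylcyclohexane-1-carboxylic acid (racemic) | CCCCC[C@H]1CC(=O)CC(=O)[C@@]1(Oc1cc(OCc2ccccc2)cc(C)c1C(=O)OC(C)(C)C)C(=O)O | intermediate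
12 | tert-butyl 4-(benzyloxy)-2-[(2,4-dioxo-6-pentylcyclohexyl)oxy]-6-methylbenzoate (racemic; trans) | CCCCC[C@H]1CC(=O)CC(=O)[C@@H]1Oc1cc(OCc2ccccc2)cc(C)c1C(=O)OC(C)(C)C | intermediate
13 | methanol | CO | starting material
14 | tert-butyl 4-(benzyloxy)-2-[(4-methoxy-2-oxo-6-pentylcyclohex-3-en-1-yl)oxy]-6-methylbenzoate (racemic; trans) | CCCCC[C@H]1CC(OC)=CC(=O)[C@@H]1Oc1cc(OCc2ccccc2)cc(C)c1C(=O)OC(C)(C)C | intermediate
15 | tert-butyl 4-(benzyloxy)-2-(2-hydroxy-4-methoxy-6-pentylphenoxy)-6-methylbenzoate | CCCCCc1cc(OC)cc(O)c1Oc1cc(OCc2ccccc2)cc(C)c1C(=O)OC(C)(C)C | intermediate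
16 | tert-butyl 4-(benzyloxy)-2-[2-(benzyloxy)-4-methoxy-6-pentylphenoxy]-6-methylbenzoate | CCCCCc1cc(OC)cc(OCc2ccccc2)c1Oc1cc(OCc2ccccc2)cc(C)c1C(=O)OC(C)(C)C | intermediate
17 | hexanoyl chloride | CCCCCC(=O)Cl | starting material
18 | N,O-dimethylhydroxylamine hydrochloride | CNOC.Cl | starting material
19 | N-methoxy-N-methylhexanamide | CCCCCC(=O)N(C)OC | intermediate
20 | lithiated 16 (lithium on the C4a methylene) | [Li]Cc1cc(OCc2ccccc2)cc(Oc2c(CCCCC)cc(OC)cc2OCc2ccccc2)c1C(=O)OC(C)(C)C | intermediate
21 | tert-butyl 4-(benzyloxy)-2-[2-(benzyloxy)-4-methoxy-6-pentylphenoxy]-6-(2-oxoheptyl)benzoate | CCCCCC(=O)Cc1cc(OCc2ccccc2)cc(Oc2c(CCCCC)cc(OC)cc2OCc2ccccc2)c1C(=O)OC(C)(C)C | intermediate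
22 | 4-(benzyloxy)-2-[2-(benzyloxy)-4-methoxy-6-pentylphenoxy]-6-(2-oxoheptyl)benzoic acid | CCCCCC(=O)Cc1cc(OCc2ccccc2)cc(Oc2c(CCCCC)cc(OC)cc2OCc2ccccc2)c1C(=O)O | intermediate
23 | 6-(benzyloxy)-8-[2-(benzyloxy)-4-methoxy-6-pentylphenoxy]-3-pentyl-1H-isochromen-1-one | CCCCCc1cc2cc(OCc3ccccc3)cc(Oc3c(OCc4ccccc4)cc(OC)cc3CCCCC)c2c(=O)o1 | intermediate
24 | 6-hydroxy-8-(2-hydroxy-4-methoxy-6-pentylphenoxy)-3-pentyl-1H-isochromen-1-one (NP-007099) | CCCCCc1cc2cc(O)cc(Oc3c(O)cc(OC)cc3CCCCC)c2c(=O)o1 | target

## Step count and risks

Total step count: 12. Longest linear sequence: 11 (steps 1 to 8 and 10 to 12). Step 9 is a one-step side branch.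

**Step 4 (bears the label "Proposed new method:").**
- What may go wrong: reversal of the conjugate addition at the crowded C1'–C6' bond may outrun ring closure. The enone may be consumed by self-condensation. The malonate anion may slowly attack the ring A ester.
- Fallback, all known reaction types, with the ether bond made on a preformed ring B. It sets out from 8 and 5 and comes back at 14.
- Dimethyl malonate and 8 with NaOMe in refluxing MeOH give methyl 2,4-dioxo-6-pentylcyclohexane-1-carboxylate F1.
- Aqueous NaOH and then warm dilute HCl give 5-pentylcyclohexane-1,3-dione F2.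
- MeOH with catalytic p-TsOH gives 3-methoxy-5-pentylcyclohex-2-en-1-one F3. Only one enol ether is possible because the dione is symmetric.
- Kinetic α'-deprotonation with LiN(iPr)2 in THF at −78 °C and bromination with NBS, anti to the pentyl group, give trans-6-bromo-3-methoxy-5-pentylcyclohex-2-en-1-one F4.
- The potassium phenoxide of 5 (K2CO3, acetone, rt or below, to favour substitution over loss of HBr) displaces bromide from this α-bromo ketone with inversion. This gives the cis epimer of 14, F5, which epimerises at the α-carbon under the carbonate to 14. Either epimer serves, since the centre is erased in step 7.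
- This path also fixes the position of the methoxy group without relying on step 6.

**Step 6.**
- What may go wrong: poor site selectivity between the C4' and C2' carbonyl groups in the enol ether formation.
- Fallback: the order of events is changed so that a quaternary centre enforces the selectivity. It sets out from 10 and comes back at 14.
- The enol etherification (MeOH, catalytic p-TsOH, 3 Å molecular sieves) is run on 10 while C1' still carries both the aryloxy and the ester group. C2' is then neopentyl-like, and the well-known bias of 4,4-disubstituted cyclohexane-1,3-diones applies. The product is methyl 1-[5-(benzyloxy)-2-(tert-butoxycarbonyl)-3-methylphenoxy]-4-methoxy-2-oxo-6-pentylcyclohex-3-ene-1-carboxylate F6.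
- Krapcho dealkoxycarbonylation (LiCl, H2O, DMSO, 130 °C) then removes the C1' ester. Chloride attacks the ester methyl group, whose carboxylate is the better leaving group compared with the vinylogous ester, and CO2 is lost to give 14.
- This path also bypasses the hydroxide-dependent step 5.

**Step 7.**
- What may go wrong: hydride abstraction may be sluggish. The electron-rich phenol may be over-oxidised as it forms. The aryloxy group may be lost from C1' on prolonged heating.
- Fallback: dehydrogenation by selenoxide elimination at low temperature instead of hydride abstraction. It sets out from 14 and comes back at 15.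
- LiN(iPr)2 (1.05 equiv, THF, −78 °C) removes the C1' proton, which is far more acidic than the C4a methyl. PhSeBr, approaching anti to the pentyl group, gives tert-butyl 4-(benzyloxy)-2-{[4-methoxy-2-oxo-6-pentyl-1-(phenylselanyl)cyclohex-3-en-1-yl]oxy}-6-methylbenzoate F7, with selenium syn to the C6' hydrogen.
- H2O2 and pyridine in CH2Cl2 at 0 °C give the corresponding selenoxide F8. It undergoes syn elimination across C1'–C6', and the cross-conjugated dienone tautomerises to 15.

Further compounds
F1 | step 4 | methyl 2,4-dioxo-6-pentylcyclohexane-1-carboxylate (racemic; trans) | CCCCC[C@H]1CC(=O)CC(=O)[C@@H]1C(=O)OC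
F2 | step 4 | 5-pentylcyclohexane-1,3-dione | CCCCCC1CC(=O)CC(=O)C1
F3 | step 4 | 3-methoxy-5-pentylcyclohex-2-en-1-one (racemic) | CCCCC[C@H]1CC(OC)=CC(=O)C1
F4 | step 4 | trans-6-bromo-3-methoxy-5-pentylcyclohex-2-en-1-one (racemic) | CCCCC[C@H]1CC(OC)=CC(=O)[C@@H]1Br
F5 | step 4 | cis epimer of 14 (racemic) | CCCCC[C@H]1CC(OC)=CC(=O)[C@H]1Oc1cc(OCc2ccccc2)cc(C)c1C(=O)OC(C)(C)C
F6 | step 6 | methyl 1-[5-(benzyloxy)-2-(tert-butoxycarbonyl)-3-methylphenoxy]-4-methoxy-2-oxo-6-pentylcyclohex-3-ene-1-carboxylate (racemic) | CCCCC[C@H]1CC(OC)=CC(=O)[C@@]1(Oc1cc(OCc2ccccc2)cc(C)c1C(=O)OC(C)(C)C)C(=O)OC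
F7 | step 7 | tert-butyl 4-(benzyloxy)-2-{[4-methoxy-2-oxo-6-pentyl-1-(phenylselanyl)cyclohex-3-en-1-yl]oxy}-6-methylbenzoate (racemic; selenium trans to pentyl) | CCCCC[C@H]1CC(OC)=CC(=O)[C@@]1([Se]c1ccccc1)Oc1cc(OCc2ccccc2)cc(C)c1C(=O)OC(C)(C)C
F8 | step 7 | selenoxide of F7 | CCCCC[C@H]1CC(OC)=CC(=O)[C@@]1([Se](=O)c1ccccc1)Oc1cc(OCc2ccccc2)cc(C)c1C(=O)OC(C)(C)C
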